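**Strategy.** Everything rests on cutting the O1–C8a bond of ring C in the upper flavan. Ring A has its C7 hydroxyl para to the fusion carbon C4a, while O1 is bound to C8a, the neighbour of C4a, so ring A can travel as a plain 4-hydroxyphenyl group. Its oxidation in methanol gives a 4-methoxycyclohexa-2,5-dienone; in one operation the freed C2 alkoxide then adds to a dienone β-carbon (the future C8a), which closes ring C, and acid expels methanol from C4a to restore the phenol. The precursor is this quinol methyl ether with the C2 oxygen silylated, the C3 oxygen benzylated, C2, C3 and C4 already set, and ring D carried as a dibenzylated, ketal-masked acetophenone.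

Key step: step 14

Conventions: flavan numbering (O1, C2, C3, C4, C4a to C8a; rings A, B, C) is used for the upper unit throughout, also in open-chain intermediates; O2 and O3 are the oxygens on C2 and C3. Ring D is the benzo ring of the chromanone, ring F its pyranone ring, ring E its trihydroxyphenyl group.

Assumption: the facial sense quoted for the diene in step 7 and the oxaziridine in step 8 follows the accepted models for simple (E)-enones and (Z)-enolates; if this substrate responds the other way, the antipodal ligand or reagent is used without other change.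

Step 1
Reactants: 1 2-bromoresorcinol
Product: 2 1-(3-bromo-2,4-dihydroxyphenyl)ethan-1-one
Conditions: AcOH, BF3·OEt2, 90 °C
Reagents that add atoms: acetic acid, CC(=O)O
Why: Friedel–Crafts (Nencki-type) C-acylation of a resorcinol, in which the two activated positions are equivalent, so only one ketone can form.

Step 2
Reactants: 2 bromo dihydroxy acetophenone
Product: 3 1-[2,4-bis(benzyloxy)-3-bromophenyl]ethan-1-one
Conditions: BnBr, K2CO3, DMF, 70 °C
Reagents that add atoms: benzyl bromide, BrCc1ccccc1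
Why: Williamson etherification of both phenols, with heating to overcome the hydrogen bond of the hydroxyl next to the acetyl group.

Step 3
Reactants: 3 dibenzyl bromo ketone
Product: 4 2-[2,4-bis(benzyloxy)-3-bromophenyl]-2-methyl-1,3-dioxolane
Conditions: HOCH2CH2OH, TsOH (cat.), toluene, reflux, Dean–Stark
Reagents that add atoms: ethane-1,2-diol, OCCO
Why: acid-catalysed ketalisation with azeotropic removal of water masks the methyl ketone against the organolithium, enolate and hydride steps that follow.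

Step 4
Reactants: 4 bromo ketal
Product: 6 2,6-bis(benzyloxy)-3-(2-methyl-1,3-dioxolan-2-yl)benzaldehyde, via aryllithium 5 (not isolated)
Conditions: n-BuLi, THF, −78 °C; DMF, −78 → 0 °C; H2O
Reagents that add atoms: N,N-dimethylformamide, CN(C)C=O
Why: bromine–lithium exchange, which is faster than any deprotonation at −78 °C, followed by formylation of the aryllithium (Bouveault aldehyde synthesis).

Step 5
Reactants: 7 5-bromo-1,2,3-tris(benzyloxy)benzene
Product: 9 1-[3,4,5-tris(benzyloxy)phenyl]ethan-1-one, via aryllithium 8 (not isolated)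
Conditions: n-BuLi, THF, −78 °C; MeC(O)N(OMe)Me, −78 → 0 °C; H2O
Reagents that add atoms: N-methoxy-N-methylacetamide, CC(=O)N(C)OC
Why: bromine–lithium exchange and Weinreb ketone synthesis, in which the chelated tetrahedral adduct prevents a second addition.

Step 6
Reactants: 6 ring D aldehyde; 9 ring B acetophenone
Product: 10 (E)-chalcone bearing ring D on the β-carbon
Conditions: KOH (aq.), EtOH/THF, rt
Reagents that add atoms: none
Why: Claisen–Schmidt condensation of a non-enolisable aldehyde with a methyl ketone, the E1cB dehydration giving the (E)-enone.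

Step 7
Reactants: 10 chalcone; 11 [4-(tert-butyldimethylsilyloxy)phenyl]boronic acid
Product: 12 (S)-β,β-diaryl ketone (C4 set)
Conditions: [Rh(C2H4)2Cl]2 (2.5 mol%), (1R,4R)-2,5-diphenylbicyclo[2.2.2]octa-2,5-diene (5.5 mol%), KOH (aq., 0.2 equiv), 1,4-dioxane/H2O 10:1, 40 °C
Reagents that add atoms: none
Why: Hayashi–Miyaura conjugate addition, in which the aryl–rhodium species formed by transmetalation inserts the enone and the twofold-symmetric chiral diene steers the aryl group to the Re face of the β-carbon, setting C4 as S.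

Step 8
Reactants: 12 β,β-diaryl ketone
Product: 14 (2S,3S)-α-hydroxy ketone (C3 set), via sodium enolate 13 (not isolated)
Conditions: NaN(SiMe3)2, THF, −78 °C; (+)-(camphorsulfonyl)oxaziridine, −78 → −40 °C; H2O
Reagents that add atoms: (+)-(camphorsulfonyl)oxaziridine, CC1(C)[C@@H]2CC[C@]13CS(=O)(=O)N4O[C@@]34C2
Why: Davis oxidation of the (Z)-sodium enolate, in which the enolate carbon attacks the oxaziridine oxygen and the chiral reagent selects the enolate face that gives C3 as S (reagent control, the C4 centre being a secondary influence).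

Step 9
Reactants: 14 α-hydroxy ketone
Product: 15 (2S,3S)-α-benzyloxy ketone
Conditions: BnOC(=NH)CCl3, CF3SO3H (cat.), CH2Cl2/cyclohexane, 0 °C → rt
Reagents that add atoms: benzyl 2,2,2-trichloroacetimidate, ClC(Cl)(Cl)C(=N)OCc1ccccc1
Why: acid-catalysed O-benzylation with a trichloroacetimidate, chosen because it avoids the basic conditions that would epimerise or isomerise an α-hydroxy ketone.

Step 10
Reactants: 15 α-benzyloxy ketone
Product: 16 (1R,2S,3S)-anti alcohol (C2 set)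
Conditions: Zn(BH4)2, Et2O/CH2Cl2, −78 → −20 °C
Reagents that add atoms: none
Why: chelation-controlled hydride reduction (Cram chelate model), in which zinc bridges the carbonyl and the C3 benzyloxy oxygen and hydride enters opposite the diarylmethyl group, giving the anti alcohol with C2 as R.

Step 11
Reactants: 16 anti alcohol
Product: 17 bis-silyl ether (O2 and the ring A oxygen silylated)
Conditions: TBSOTf, 2,6-lutidine, CH2Cl2, −78 → 0 °C
Reagents that add atoms: tert-butyldimethylsilyl trifluoromethanesulfonate, CC(C)(C)[Si](C)(C)OS(=O)(=O)C(F)(F)F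
Why: silylation of the hindered benzylic alcohol with a silyl triflate, so that O2 cannot attack C4a during the phenol oxidation.

Step 12
Reactants: 17 bis-silyl ether
Product: 18 ring A phenol with O2 still silylated
Conditions: K2CO3, MeOH/THF, rt
Reagents that add atoms: none
Why: base-mediated methanolysis cleaves the aryl silyl ether selectively, because a phenoxide leaves silicon far more readily than a secondary alkoxide.

Step 13
Reactants: 18 phenol
Product: 19 quinol methyl ether with O2 silylated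
Conditions: PhI(OAc)2, NaHCO3, MeOH/CH2Cl2, −10 °C
Reagents that add atoms: methanol, CO
Why: oxidative dearomatisation of a para-alkylphenol by a trivalent iodine reagent, methanol attacking the para carbon (C4a) of the aryloxyiodine intermediate while the bicarbonate buffer protects the dioxolane and suppresses acid-induced loss of methanol.

Step 14
Reactants: 19 quinol methyl ether with O2 silylated
Product: 23 4-arylflavan with free C7 hydroxyl (ring D acetyl unmasked), via hydroxy quinol ether 20 (not isolated), via oxa-Michael adduct 21 (not isolated), via ketal flavan 22 (not isolated)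
Conditions: Bu4NF, THF, 0 °C → rt; solvent change to CH2Cl2; CF3CO2H, 0 °C; then H2O, rt
Reagents that add atoms: water, O
Why: Fluoride removes the C2 silyl group and the alkoxide of 20 adds to C8a, a β-carbon of the cross-conjugated dienone (intramolecular oxa-Michael addition), forming O1–C8a and closing ring C to give 21; CF3CO2H then enolises the C7 ketone, ionises the doubly allylic C4a–OMe bond and the cation loses the C8a proton to give phenol 22, after which added water hydrolyses the dioxolane to 23. The closest known reaction type is the dearomatisation, conjugate addition, rearomatisation sequence of 4-alkoxycyclohexa-2,5-dienones with heteroatom nucleophiles, together with alkoxide cyclisations onto cyclohexadienones. Ring C closes in the 6-exo-trig mode, the attacked C8a=C8 bond lying outside the new ring. No lasting stereocentre is formed: C4a and C8a of 21 are transient and become sp2, while C2, C3 and C4 keep their configuration because none of their bonds is broken. The step needs conjugate addition by O2 alone, which is secured by the methoxy group already on C4a (no spiro-ether), by the benzyl ethers on O3 and on both ring D oxygens (no five-membered or ring D closure), and by the symmetry of the dienone (either β-carbon converges on one arene). Acid is admitted only after the addition, so the dienone with its C4 hydrogen never meets acid and quinone methide formation is avoided.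

Step 15
Reactants: 23 flavan acetophenone
Product: 24 ring D ortho-hydroxy acetophenone
Conditions: MgBr2·OEt2, toluene/Et2O, 80 °C
Reagents that add atoms: none
Why: chelation-assisted ether cleavage, in which magnesium held between the acetyl oxygen and the ortho benzyloxy oxygen activates only that benzyl group towards SN2 attack by bromide, so the other five benzyl ethers remain.

Step 16
Reactants: 24 diphenol
Product: 25 bis(methoxymethyl) ether
Conditions: NaH, MOMCl, DMF, 0 °C → rt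
Reagents that add atoms: chloromethyl methyl ether, COCCl
Why: Williamson-type alkylation of both phenoxides gives acetals that withstand the basic condensation and epoxidation and fall off in the acid step that closes ring F.

Step 17
Reactants: 25 bis(methoxymethyl) ether; 26 3,4,5-tris(benzyloxy)benzaldehyde
Product: 27 (E)-chalcone carrying rings D and E
Conditions: KOH (aq.), EtOH/THF, rt
Reagents that add atoms: none
Why: Claisen–Schmidt condensation gives the (E)-enone that holds all carbons of rings E and F.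

Step 18
Reactants: 27 chalcone
Product: 28 trans-(2R,3S)-epoxy ketone
Conditions: poly-L-leucine, urea·H2O2, DBU, THF, rt
Reagents that add atoms: urea–hydrogen peroxide, NC(N)=O.OO
Why: Juliá–Colonna epoxidation (Weitz–Scheffer addition of hydroperoxide and closure of the peroxy enolate), the helical peptide directing hydroperoxide to the enone face that gives the (2R,3S)-epoxide, whose trans geometry follows from the (E)-alkene.

Step 19
Reactants: 28 epoxy ketone
Product: 30 octabenzyl ether of the target, via phenolic epoxide 29 (not isolated)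
Conditions: HCl (conc.), MeOH/THF, 50 °C
Reagents that add atoms: none
Why: acid cleaves both methoxymethyl acetals and the ring D hydroxyl then opens the protonated epoxide at its benzylic carbon with inversion (6-endo epoxide opening), so the (2R,3S)-epoxide gives the 2,3-trans (2R,3R)-dihydroflavonol, C3 keeping its configuration because its C–O bond is not broken.

Step 20
Reactants: 30 octabenzyl ether
Product: 31 target CNP0321606.1
Conditions: H2 (1 atm), Pd(OH)2/C, THF/MeOH, rt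
Reagents that add atoms: none
Why: catalytic hydrogenolysis removes all eight O-benzyl groups, while the cyclic benzylic ethers and the aryl ketone are expected to survive these mild conditions.

**Compound list**

1 | 2-bromobenzene-1,3-diol (2-bromoresorcinol) | Oc1cccc(O)c1Br | starting material
2 | 1-(3-bromo-2,4-dihydroxyphenyl)ethan-1-one | CC(=O)c1ccc(O)c(Br)c1O | intermediate
3 | 1-[2,4-bis(benzyloxy)-3-bromophenyl]ethan-1-one | CC(=O)c1ccc(OCc2ccccc2)c(Br)c1OCc1ccccc1 | intermediate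
4 | 2-[2,4-bis(benzyloxy)-3-bromophenyl]-2-methyl-1,3-dioxolane | CC1(OCCO1)c1ccc(OCc2ccccc2)c(Br)c1OCc1ccccc1 | intermediate
5 | [2,6-bis(benzyloxy)-3-(2-methyl-1,3-dioxolan-2-yl)phenyl]lithium | CC1(OCCO1)c1ccc(OCc2ccccc2)c([Li])c1OCc1ccccc1 | intermediate
6 | 2,6-bis(benzyloxy)-3-(2-methyl-1,3-dioxolan-2-yl)benzaldehyde | CC1(OCCO1)c1ccc(OCc2ccccc2)c(C=O)c1OCc1ccccc1 | intermediate
7 | 5-bromo-1,2,3-tris(benzyloxy)benzene | Brc1cc(OCc2ccccc2)c(OCc2ccccc2)c(OCc2ccccc2)c1 | starting material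
8 | [3,4,5-tris(benzyloxy)phenyl]lithium | [Li]c1cc(OCc2ccccc2)c(OCc2ccccc2)c(OCc2ccccc2)c1 | intermediate
9 | 1-[3,4,5-tris(benzyloxy)phenyl]ethan-1-one | CC(=O)c1cc(OCc2ccccc2)c(OCc2ccccc2)c(OCc2ccccc2)c1 | intermediate
10 | (E)-3-[2,6-bis(benzyloxy)-3-(2-methyl-1,3-dioxolan-2-yl)phenyl]-1-[3,4,5-tris(benzyloxy)phenyl]prop-2-en-1-one | CC1(OCCO1)c1ccc(OCc2ccccc2)c(/C=C/C(=O)c2cc(OCc3ccccc3)c(OCc3ccccc3)c(OCc3ccccc3)c2)c1OCc1ccccc1 | intermediate
11 | [4-(tert-butyldimethylsilyloxy)phenyl]boronic acid | CC(C)(C)[Si](C)(C)Oc1ccc(cc1)B(O)O | starting material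
12 | (3S)-3-[2,6-bis(benzyloxy)-3-(2-methyl-1,3-dioxolan-2-yl)phenyl]-3-[4-(tert-butyldimethylsilyloxy)phenyl]-1-[3,4,5-tris(benzyloxy)phenyl]propan-1-one | CC1(OCCO1)c1ccc(OCc2ccccc2)c([C@@H](CC(=O)c2cc(OCc3ccccc3)c(OCc3ccccc3)c(OCc3ccccc3)c2)c2ccc(O[Si](C)(C)C(C)(C)C)cc2)c1OCc1ccccc1 | intermediate
13 | sodium (1Z,3S)-3-[2,6-bis(benzyloxy)-3-(2-methyl-1,3-dioxolan-2-yl)phenyl]-3-[4-(tert-butyldimethylsilyloxy)phenyl]-1-[3,4,5-tris(benzyloxy)phenyl]prop-1-en-1-olate | CC1(OCCO1)c1ccc(OCc2ccccc2)c([C@@H](/C=C(\[O-])c2cc(OCc3ccccc3)c(OCc3ccccc3)c(OCc3ccccc3)c2)c2ccc(O[Si](C)(C)C(C)(C)C)cc2)c1OCc1ccccc1.[Na+] | intermediate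
14 | (2S,3S)-3-[2,6-bis(benzyloxy)-3-(2-methyl-1,3-dioxolan-2-yl)phenyl]-3-[4-(tert-butyldimethylsilyloxy)phenyl]-2-hydroxy-1-[3,4,5-tris(benzyloxy)phenyl]propan-1-one | CC1(OCCO1)c1ccc(OCc2ccccc2)c([C@@H]([C@H](O)C(=O)c2cc(OCc3ccccc3)c(OCc3ccccc3)c(OCc3ccccc3)c2)c2ccc(O[Si](C)(C)C(C)(C)C)cc2)c1OCc1ccccc1 | intermediate
15 | (2S,3S)-2-(benzyloxy)-3-[2,6-bis(benzyloxy)-3-(2-methyl-1,3-dioxolan-2-yl)phenyl]-3-[4-(tert-butyldimethylsilyloxy)phenyl]-1-[3,4,5-tris(benzyloxy)phenyl]propan-1-one | CC1(OCCO1)c1ccc(OCc2ccccc2)c([C@@H]([C@H](OCc2ccccc2)C(=O)c2cc(OCc3ccccc3)c(OCc3ccccc3)c(OCc3ccccc3)c2)c2ccc(O[Si](C)(C)C(C)(C)C)cc2)c1OCc1ccccc1 | intermediate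
16 | (1R,2S,3S)-2-(benzyloxy)-3-[2,6-bis(benzyloxy)-3-(2-methyl-1,3-dioxolan-2-yl)phenyl]-3-[4-(tert-butyldimethylsilyloxy)phenyl]-1-[3,4,5-tris(benzyloxy)phenyl]propan-1-ol | CC1(OCCO1)c1ccc(OCc2ccccc2)c([C@@H]([C@H](OCc2ccccc2)[C@H](O)c2cc(OCc3ccccc3)c(OCc3ccccc3)c(OCc3ccccc3)c2)c2ccc(O[Si](C)(C)C(C)(C)C)cc2)c1OCc1ccccc1 | intermediate
17 | tert-butyldimethylsilyl ether of 16 at the C1 hydroxyl, (1R,2S,3S)-2-(benzyloxy)-3-[2,6-bis(benzyloxy)-3-(2-methyl-1,3-dioxolan-2-yl)phenyl]-1-(tert-butyldimethylsilyloxy)-3-[4-(tert-butyldimethylsilyloxy)phenyl]-1-[3,4,5-tris(benzyloxy)phenyl]propane | CC1(OCCO1)c1ccc(OCc2ccccc2)c([C@@H]([C@H](OCc2ccccc2)[C@H](O[Si](C)(C)C(C)(C)C)c2cc(OCc3ccccc3)c(OCc3ccccc3)c(OCc3ccccc3)c2)c2ccc(O[Si](C)(C)C(C)(C)C)cc2)c1OCc1ccccc1 | intermediate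
18 | 4-[(1S,2S,3R)-2-(benzyloxy)-1-[2,6-bis(benzyloxy)-3-(2-methyl-1,3-dioxolan-2-yl)phenyl]-3-(tert-butyldimethylsilyloxy)-3-[3,4,5-tris(benzyloxy)phenyl]propyl]phenol | CC1(OCCO1)c1ccc(OCc2ccccc2)c([C@@H]([C@H](OCc2ccccc2)[C@H](O[Si](C)(C)C(C)(C)C)c2cc(OCc3ccccc3)c(OCc3ccccc3)c(OCc3ccccc3)c2)c2ccc(O)cc2)c1OCc1ccccc1 | intermediate
19 | 4-[(1S,2S,3R)-2-(benzyloxy)-1-[2,6-bis(benzyloxy)-3-(2-methyl-1,3-dioxolan-2-yl)phenyl]-3-(tert-butyldimethylsilyloxy)-3-[3,4,5-tris(benzyloxy)phenyl]propyl]-4-methoxycyclohexa-2,5-dien-1-one | CC1(OCCO1)c1ccc(OCc2ccccc2)c([C@@H]([C@H](OCc2ccccc2)[C@H](O[Si](C)(C)C(C)(C)C)c2cc(OCc3ccccc3)c(OCc3ccccc3)c(OCc3ccccc3)c2)C2(OC)C=CC(=O)C=C2)c1OCc1ccccc1 | intermediate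
20 | 4-[(1S,2S,3R)-2-(benzyloxy)-1-[2,6-bis(benzyloxy)-3-(2-methyl-1,3-dioxolan-2-yl)phenyl]-3-hydroxy-3-[3,4,5-tris(benzyloxy)phenyl]propyl]-4-methoxycyclohexa-2,5-dien-1-one | CC1(OCCO1)c1ccc(OCc2ccccc2)c([C@@H]([C@H](OCc2ccccc2)[C@H](O)c2cc(OCc3ccccc3)c(OCc3ccccc3)c(OCc3ccccc3)c2)C2(OC)C=CC(=O)C=C2)c1OCc1ccccc1 | intermediate
21 | (2R,3S,4S)-3-(benzyloxy)-4-[2,6-bis(benzyloxy)-3-(2-methyl-1,3-dioxolan-2-yl)phenyl]-4a-methoxy-2-[3,4,5-tris(benzyloxy)phenyl]-2,3,4,4a,8,8a-hexahydro-7H-chromen-7-one (cis ring fusion expected; the transient centres C4a and C8a are left unassigned) | CC1(OCCO1)c1ccc(OCc2ccccc2)c([C@@H]2C3(OC)C=CC(=O)CC3O[C@H](c3cc(OCc4ccccc4)c(OCc4ccccc4)c(OCc4ccccc4)c3)[C@H]2OCc2ccccc2)c1OCc1ccccc1 | intermediate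
22 | (2R,3S,4S)-3-(benzyloxy)-4-[2,6-bis(benzyloxy)-3-(2-methyl-1,3-dioxolan-2-yl)phenyl]-2-[3,4,5-tris(benzyloxy)phenyl]-3,4-dihydro-2H-chromen-7-ol | CC1(OCCO1)c1ccc(OCc2ccccc2)c([C@@H]2c3ccc(O)cc3O[C@H](c3cc(OCc4ccccc4)c(OCc4ccccc4)c(OCc4ccccc4)c3)[C@H]2OCc2ccccc2)c1OCc1ccccc1 | intermediate
23 | 1-{2,4-bis(benzyloxy)-3-[(2R,3S,4S)-3-(benzyloxy)-7-hydroxy-2-[3,4,5-tris(benzyloxy)phenyl]-3,4-dihydro-2H-chromen-4-yl]phenyl}ethan-1-one | CC(=O)c1ccc(OCc2ccccc2)c([C@@H]2c3ccc(O)cc3O[C@H](c3cc(OCc4ccccc4)c(OCc4ccccc4)c(OCc4ccccc4)c3)[C@H]2OCc2ccccc2)c1OCc1ccccc1 | intermediate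
24 | 1-{4-(benzyloxy)-3-[(2R,3S,4S)-3-(benzyloxy)-7-hydroxy-2-[3,4,5-tris(benzyloxy)phenyl]-3,4-dihydro-2H-chromen-4-yl]-2-hydroxyphenyl}ethan-1-one | CC(=O)c1ccc(OCc2ccccc2)c([C@@H]2c3ccc(O)cc3O[C@H](c3cc(OCc4ccccc4)c(OCc4ccccc4)c(OCc4ccccc4)c3)[C@H]2OCc2ccccc2)c1O | intermediate
25 | 1-{4-(benzyloxy)-3-[(2R,3S,4S)-3-(benzyloxy)-7-(methoxymethoxy)-2-[3,4,5-tris(benzyloxy)phenyl]-3,4-dihydro-2H-chromen-4-yl]-2-(methoxymethoxy)phenyl}ethan-1-one | CC(=O)c1ccc(OCc2ccccc2)c([C@@H]2c3ccc(OCOC)cc3O[C@H](c3cc(OCc4ccccc4)c(OCc4ccccc4)c(OCc4ccccc4)c3)[C@H]2OCc2ccccc2)c1OCOC | intermediate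
26 | 3,4,5-tris(benzyloxy)benzaldehyde | O=Cc1cc(OCc2ccccc2)c(OCc2ccccc2)c(OCc2ccccc2)c1 | starting material
27 | (E)-1-{4-(benzyloxy)-3-[(2R,3S,4S)-3-(benzyloxy)-7-(methoxymethoxy)-2-[3,4,5-tris(benzyloxy)phenyl]-3,4-dihydro-2H-chromen-4-yl]-2-(methoxymethoxy)phenyl}-3-[3,4,5-tris(benzyloxy)phenyl]prop-2-en-1-one | O=C(/C=C/c1cc(OCc2ccccc2)c(OCc2ccccc2)c(OCc2ccccc2)c1)c1ccc(OCc2ccccc2)c([C@@H]2c3ccc(OCOC)cc3O[C@H](c3cc(OCc4ccccc4)c(OCc4ccccc4)c(OCc4ccccc4)c3)[C@H]2OCc2ccccc2)c1OCOC | intermediate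
28 | {4-(benzyloxy)-3-[(2R,3S,4S)-3-(benzyloxy)-7-(methoxymethoxy)-2-[3,4,5-tris(benzyloxy)phenyl]-3,4-dihydro-2H-chromen-4-yl]-2-(methoxymethoxy)phenyl}{(2R,3S)-3-[3,4,5-tris(benzyloxy)phenyl]oxiran-2-yl}methanone | O=C([C@@H]1O[C@H]1c1cc(OCc2ccccc2)c(OCc2ccccc2)c(OCc2ccccc2)c1)c1ccc(OCc2ccccc2)c([C@@H]2c3ccc(OCOC)cc3O[C@H](c3cc(OCc4ccccc4)c(OCc4ccccc4)c(OCc4ccccc4)c3)[C@H]2OCc2ccccc2)c1OCOC | intermediate
29 | {4-(benzyloxy)-3-[(2R,3S,4S)-3-(benzyloxy)-7-hydroxy-2-[3,4,5-tris(benzyloxy)phenyl]-3,4-dihydro-2H-chromen-4-yl]-2-hydroxyphenyl}{(2R,3S)-3-[3,4,5-tris(benzyloxy)phenyl]oxiran-2-yl}methanone | O=C([C@@H]1O[C@H]1c1cc(OCc2ccccc2)c(OCc2ccccc2)c(OCc2ccccc2)c1)c1ccc(OCc2ccccc2)c([C@@H]2c3ccc(O)cc3O[C@H](c3cc(OCc4ccccc4)c(OCc4ccccc4)c(OCc4ccccc4)c3)[C@H]2OCc2ccccc2)c1O | intermediate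
30 | (2R,3R)-7-(benzyloxy)-8-[(2R,3S,4S)-3-(benzyloxy)-7-hydroxy-2-[3,4,5-tris(benzyloxy)phenyl]-3,4-dihydro-2H-chromen-4-yl]-3-hydroxy-2-[3,4,5-tris(benzyloxy)phenyl]-2,3-dihydro-4H-chromen-4-one | O=C1c2ccc(OCc3ccccc3)c([C@@H]3c4ccc(O)cc4O[C@H](c4cc(OCc5ccccc5)c(OCc5ccccc5)c(OCc5ccccc5)c4)[C@H]3OCc3ccccc3)c2O[C@H](c2cc(OCc3ccccc3)c(OCc3ccccc3)c(OCc3ccccc3)c2)[C@H]1O | intermediate
31 | (2R,3R)-8-[(2R,3S,4S)-3,7-dihydroxy-2-(3,4,5-trihydroxyphenyl)-3,4-dihydro-2H-chromen-4-yl]-3,7-dihydroxy-2-(3,4,5-trihydroxyphenyl)-2,3-dihydro-4H-chromen-4-one (CNP0321606.1) | O=C1c2ccc(O)c([C@@H]3c4ccc(O)cc4O[C@H](c4cc(O)c(O)c(O)c4)[C@H]3O)c2O[C@H](c2cc(O)c(O)c(O)c2)[C@H]1O | target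

**Step count and risks**

Total: 20 steps. Longest linear sequence: 19 steps (steps 1 to 4 and 6 to 20, from 1); step 5 is a one-step branch.

Steps most likely to fail:

1. Step 14. The conjugate addition of the hindered alkoxide may be slow or reversible, and in the acid phase retro-addition followed by loss of methanol towards a quinone methide may outrun the intended elimination. The fallback closes ring C at O1–C2 instead, with the C8a oxygen brought in on ring A; it sets out from 10 and comes back at 23. Commercial 4-bromoresorcinol is protected with MOMCl/NaH as 1-bromo-2,4-bis(methoxymethoxy)benzene F1 and converted by Miyaura borylation (B2pin2, PdCl2(dppf), KOAc, dioxane, 80 °C) into the pinacol boronate F2. Addition of F2 to 10 under the conditions of step 7 should give the (S)-ketone F3. The operations of steps 8 to 10 then lead through the sodium enolate F4 to the α-hydroxy ketone F5, its benzyl ether F6 and the anti alcohol F7. HCl in MeOH/THF at 50 °C finally removes both methoxymethyl groups and the dioxolane and closes ring C by attack of the C8a hydroxyl on the benzylic C2 cation (SN1 cyclodehydration, the nucleophile entering opposite the C3 benzyloxy group to favour the 2,3-trans flavan), which is 23.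

2. Step 7. Insertion of an enone whose β-aryl group carries two ortho substituents may be slow, so that protodeboronation of 11 overtakes addition and facial selectivity erodes. The fallback replaces asymmetric catalysis by racemic addition and resolution; it sets out from 10 and comes back at 12. The Grignard reagent [4-(tert-butyldimethylsilyloxy)phenyl]magnesium bromide F8, made from commercial (4-bromophenoxy)(tert-butyl)dimethylsilane and Mg in THF, is added in the presence of CuBr·SMe2 (10 mol%) at −40 °C to give the racemic ketone F9. Preparative chromatography on a chiral stationary phase then separates 12 from its (R)-enantiomer F10, which is set aside.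

3. Step 13. The oxidised phenol may lose the C4 proton (quinone methide formation followed by addition of methanol at C4, which would also scramble C4), or the electron-rich benzyloxyarenes may be over-oxidised. The fallback dearomatises with singlet oxygen, which avoids a phenoxenium ion; it sets out from 18 and comes back at 23 by way of 22. 2KHSO5·KHSO4·K2SO4 with NaHCO3 in aqueous MeCN generates singlet oxygen, which should add to the phenol to give the para-hydroperoxy dienone F11; Me2S reduces it in the same flask to the para-quinol F12. Under the conditions of step 14, Bu4NF gives the diol F13, which cyclises to the 4a-hydroxy adduct F14; CF3CO2H then eliminates water in place of methanol to give 22 and, after hydrolysis of the dioxolane, 23.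

**Further compounds**

F1 | step 14 | 1-bromo-2,4-bis(methoxymethoxy)benzene | COCOc1ccc(Br)c(OCOC)c1
F2 | step 14 | 2-[2,4-bis(methoxymethoxy)phenyl]-4,4,5,5-tetramethyl-1,3,2-dioxaborolane | COCOc1ccc(B2OC(C)(C)C(C)(C)O2)c(OCOC)c1
F3 | step 14 | (3S)-3-[2,6-bis(benzyloxy)-3-(2-methyl-1,3-dioxolan-2-yl)phenyl]-3-[2,4-bis(methoxymethoxy)phenyl]-1-[3,4,5-tris(benzyloxy)phenyl]propan-1-one | CC1(OCCO1)c1ccc(OCc2ccccc2)c([C@@H](CC(=O)c2cc(OCc3ccccc3)c(OCc3ccccc3)c(OCc3ccccc3)c2)c2ccc(OCOC)cc2OCOC)c1OCc1ccccc1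
F4 | step 14 | sodium (1Z,3S)-3-[2,6-bis(benzyloxy)-3-(2-methyl-1,3-dioxolan-2-yl)phenyl]-3-[2,4-bis(methoxymethoxy)phenyl]-1-[3,4,5-tris(benzyloxy)phenyl]prop-1-en-1-olate | CC1(OCCO1)c1ccc(OCc2ccccc2)c([C@@H](/C=C(\[O-])c2cc(OCc3ccccc3)c(OCc3ccccc3)c(OCc3ccccc3)c2)c2ccc(OCOC)cc2OCOC)c1OCc1ccccc1.[Na+]
F5 | step 14 | (2S,3S)-3-[2,6-bis(benzyloxy)-3-(2-methyl-1,3-dioxolan-2-yl)phenyl]-3-[2,4-bis(methoxymethoxy)phenyl]-2-hydroxy-1-[3,4,5-tris(benzyloxy)phenyl]propan-1-one | CC1(OCCO1)c1ccc(OCc2ccccc2)c([C@@H]([C@H](O)C(=O)c2cc(OCc3ccccc3)c(OCc3ccccc3)c(OCc3ccccc3)c2)c2ccc(OCOC)cc2OCOC)c1OCc1ccccc1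
F6 | step 14 | (2S,3S)-2-(benzyloxy)-3-[2,6-bis(benzyloxy)-3-(2-methyl-1,3-dioxolan-2-yl)phenyl]-3-[2,4-bis(methoxymethoxy)phenyl]-1-[3,4,5-tris(benzyloxy)phenyl]propan-1-one | CC1(OCCO1)c1ccc(OCc2ccccc2)c([C@@H]([C@H](OCc2ccccc2)C(=O)c2cc(OCc3ccccc3)c(OCc3ccccc3)c(OCc3ccccc3)c2)c2ccc(OCOC)cc2OCOC)c1OCc1ccccc1
F7 | step 14 | (1R,2S,3S)-2-(benzyloxy)-3-[2,6-bis(benzyloxy)-3-(2-methyl-1,3-dioxolan-2-yl)phenyl]-3-[2,4-bis(methoxymethoxy)phenyl]-1-[3,4,5-tris(benzyloxy)phenyl]propan-1-ol | CC1(OCCO1)c1ccc(OCc2ccccc2)c([C@@H]([C@H](OCc2ccccc2)[C@H](O)c2cc(OCc3ccccc3)c(OCc3ccccc3)c(OCc3ccccc3)c2)c2ccc(OCOC)cc2OCOC)c1OCc1ccccc1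
F8 | step 7 | [4-(tert-butyldimethylsilyloxy)phenyl]magnesium bromide | CC(C)(C)[Si](C)(C)Oc1ccc([Mg]Br)cc1
F9 | step 7 | racemic 3-[2,6-bis(benzyloxy)-3-(2-methyl-1,3-dioxolan-2-yl)phenyl]-3-[4-(tert-butyldimethylsilyloxy)phenyl]-1-[3,4,5-tris(benzyloxy)phenyl]propan-1-one | CC1(OCCO1)c1ccc(OCc2ccccc2)c(C(CC(=O)c2cc(OCc3ccccc3)c(OCc3ccccc3)c(OCc3ccccc3)c2)c2ccc(O[Si](C)(C)C(C)(C)C)cc2)c1OCc1ccccc1
F10 | step 7 | (3R)-3-[2,6-bis(benzyloxy)-3-(2-methyl-1,3-dioxolan-2-yl)phenyl]-3-[4-(tert-butyldimethylsilyloxy)phenyl]-1-[3,4,5-tris(benzyloxy)phenyl]propan-1-one | CC1(OCCO1)c1ccc(OCc2ccccc2)c([C@H](CC(=O)c2cc(OCc3ccccc3)c(OCc3ccccc3)c(OCc3ccccc3)c2)c2ccc(O[Si](C)(C)C(C)(C)C)cc2)c1OCc1ccccc1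
F11 | step 13 | 4-[(1S,2S,3R)-2-(benzyloxy)-1-[2,6-bis(benzyloxy)-3-(2-methyl-1,3-dioxolan-2-yl)phenyl]-3-(tert-butyldimethylsilyloxy)-3-[3,4,5-tris(benzyloxy)phenyl]propyl]-4-hydroperoxycyclohexa-2,5-dien-1-one | CC1(OCCO1)c1ccc(OCc2ccccc2)c([C@@H]([C@H](OCc2ccccc2)[C@H](O[Si](C)(C)C(C)(C)C)c2cc(OCc3ccccc3)c(OCc3ccccc3)c(OCc3ccccc3)c2)C2(OO)C=CC(=O)C=C2)c1OCc1ccccc1
F12 | step 13 | 4-[(1S,2S,3R)-2-(benzyloxy)-1-[2,6-bis(benzyloxy)-3-(2-methyl-1,3-dioxolan-2-yl)phenyl]-3-(tert-butyldimethylsilyloxy)-3-[3,4,5-tris(benzyloxy)phenyl]propyl]-4-hydroxycyclohexa-2,5-dien-1-one | CC1(OCCO1)c1ccc(OCc2ccccc2)c([C@@H]([C@H](OCc2ccccc2)[C@H](O[Si](C)(C)C(C)(C)C)c2cc(OCc3ccccc3)c(OCc3ccccc3)c(OCc3ccccc3)c2)C2(O)C=CC(=O)C=C2)c1OCc1ccccc1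
F13 | step 13 | 4-[(1S,2S,3R)-2-(benzyloxy)-1-[2,6-bis(benzyloxy)-3-(2-methyl-1,3-dioxolan-2-yl)phenyl]-3-hydroxy-3-[3,4,5-tris(benzyloxy)phenyl]propyl]-4-hydroxycyclohexa-2,5-dien-1-one | CC1(OCCO1)c1ccc(OCc2ccccc2)c([C@@H]([C@H](OCc2ccccc2)[C@H](O)c2cc(OCc3ccccc3)c(OCc3ccccc3)c(OCc3ccccc3)c2)C2(O)C=CC(=O)C=C2)c1OCc1ccccc1
F14 | step 13 | (2R,3S,4S)-3-(benzyloxy)-4-[2,6-bis(benzyloxy)-3-(2-methyl-1,3-dioxolan-2-yl)phenyl]-4a-hydroxy-2-[3,4,5-tris(benzyloxy)phenyl]-2,3,4,4a,8,8a-hexahydro-7H-chromen-7-one (C4a and C8a unassigned) | CC1(OCCO1)c1ccc(OCc2ccccc2)c([C@@H]2C3(O)C=CC(=O)CC3O[C@H](c3cc(OCc4ccccc4)c(OCc4ccccc4)c(OCc4ccccc4)c3)[C@H]2OCc2ccccc2)c1OCc1ccccc1
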